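**Plan**

- Retrosynthetic cuts: C2–C1′ first (ring B, the bond that sets C2); then O1–C2 and C8–C1″ (prenyl) together in one step; then C3–C4 (ethynyl), C4–C4a (formyl) and C8a–O1 (C–H oxidation), back to 2-methylresorcinol.
- Enabling feature: ring A is mirror-symmetric about the axis O1–C8a···C6–CH3, apart from C4a-acyl versus C8-prenyl. O1 is ortho to C8, and the other carbons a [3,3] shift from O1 can reach (C4a directly, C6 by Cope relay) are quaternary. A 1,1-dimethylallyl group placed on O1 can therefore only settle at C8, and in doing so frees exactly the phenol that must close the pyranone.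
- Forward order: ring A is bought. O1 is put para to the methyl group by steric C–H borylation/oxidation (symmetric phenol, no regiochemical choice), C4 is added by ortho-formylation, O1 is capped as the tertiary allyl ether, and the aldehyde is turned into an ethynyl ketone. One thermal step then moves the C5 unit to C8 and closes ring C (chromone). Ring B is joined last.
- Stereochemistry: the only stereocentre, C2 (S), is made in step 9 by Re-face aryl transfer from a Rh(I)/(S)-biaryl bisphosphine catalyst to the chromone. Only a mildly acidic deprotection follows, so C2 never meets base (retro-oxa-Michael).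

Key step: step 8

Assumption: the (S)-configured biaryl bisphosphine is taken to direct aryl transfer to the Re face of C2 of the chromone, by analogy with Rh/(S)-biaryl bisphosphine additions to cyclic enones; if a trial run on 12 shows the opposite sense, the (R)-ligand is used and nothing else changes.

**Route**

Step 1
Reactants: 1 2-methylresorcinol
Product: 2 1,3-bis(methoxymethoxy)-2-methylbenzene
Conditions: MOMCl (2.5 equiv), i-Pr2NEt (3 equiv), CH2Cl2, 0 °C → rt
Reagents that add atoms: chloromethyl methyl ether COCCl
Why: Base-mediated O-alkylation of both phenols with an α-chloro ether (MOM acetal formation); the acetals are inert to every later step up to the final acid release.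

Step 2
Reactants: 2 1,3-bis(methoxymethoxy)-2-methylbenzene
Product: 4 3,5-bis(methoxymethoxy)-4-methylphenol, via aryl pinacol boronate 3 (not isolated)
Conditions: [Ir(OMe)(cod)]2 (1.5 mol%), dtbpy (3 mol%), B2pin2 (0.6 equiv), THF, 80 °C (sealed); then aq NaOH, 30% H2O2, 0 °C → rt
Reagents that add atoms: bis(pinacolato)diboron CC1(C)OB(OC1(C)C)B1OC(C)(C)C(C)(C)O1 (boron of 3 only); hydrogen peroxide OO
Why: Sterically governed Ir-catalysed aromatic C–H borylation goes to the only C–H that has no ortho substituent (para to the methyl group), and oxidation of the boronate gives the phenol, which places the future O1 on the mirror axis with two equivalent ortho carbons.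

Step 3
Reactants: 4 3,5-bis(methoxymethoxy)-4-methylphenol
Product: 5 6-hydroxy-2,4-bis(methoxymethoxy)-3-methylbenzaldehyde
Conditions: MgCl2 (1.5 equiv), Et3N (3.75 equiv), (CH2O)n (7 equiv), MeCN, reflux
Reagents that add atoms: paraformaldehyde (as formaldehyde) C=O
Why: Casnati–Skattebøl ortho-formylation through the magnesium phenoxide reacts only ortho to the free OH, the two ortho positions are equivalent by symmetry, and the chelated magnesium salicylaldehyde is deactivated towards a second formylation.

Step 4
Reactants: 5 6-hydroxy-2,4-bis(methoxymethoxy)-3-methylbenzaldehyde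
Product: 6 2,4-bis(methoxymethoxy)-3-methyl-6-[(2-methylbut-3-yn-2-yl)oxy]benzaldehyde
Conditions: 3-chloro-3-methylbut-1-yne (1.5 equiv), CuCl2·2H2O (1 mol%), DBU (1.5 equiv), MeCN, 0 °C → rt
Reagents that add atoms: 3-chloro-3-methylbut-1-yne CC(C)(Cl)C#C
Why: Copper-catalysed propargylic etherification via a copper acetylide/allenylidene species forms the tertiary aryl ether at the only phenol, a reaction type that works best with acidic, electron-poor phenols such as this salicylaldehyde.

Step 5
Reactants: 6 2,4-bis(methoxymethoxy)-3-methyl-6-[(2-methylbut-3-yn-2-yl)oxy]benzaldehyde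
Product: 7 2,4-bis(methoxymethoxy)-3-methyl-6-[(2-methylbut-3-en-2-yl)oxy]benzaldehyde
Conditions: H2 (1 atm), Lindlar catalyst, quinoline, EtOAc, rt
Reagents that add atoms: none
Why: Lindlar semihydrogenation stops the terminal alkyne at the vinyl stage and leaves the aryl aldehyde and the acetals untouched, which is the standard access to aryl 1,1-dimethylallyl ethers.

Step 6
Reactants: 7 2,4-bis(methoxymethoxy)-3-methyl-6-[(2-methylbut-3-en-2-yl)oxy]benzaldehyde
Product: 8 1-{2,4-bis(methoxymethoxy)-3-methyl-6-[(2-methylbut-3-en-2-yl)oxy]phenyl}prop-2-yn-1-ol (racemic)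
Conditions: HC≡CMgBr (0.5 M in THF, 1.5 equiv), THF, −40 → 0 °C; then H2O/sat. aq NH4Cl
Reagents that add atoms: ethynylmagnesium bromide C#C[Mg]Br
Why: 1,2-Addition of an alkynyl Grignard reagent to the aldehyde introduces C2 and C3; the carbinol centre is racemic and is removed by the oxidation in step 7.

Step 7
Reactants: 8 1-{2,4-bis(methoxymethoxy)-3-methyl-6-[(2-methylbut-3-en-2-yl)oxy]phenyl}prop-2-yn-1-ol
Product: 9 1-{2,4-bis(methoxymethoxy)-3-methyl-6-[(2-methylbut-3-en-2-yl)oxy]phenyl}prop-2-yn-1-one
Conditions: MnO2 (activated, 15 equiv), CH2Cl2, rt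
Reagents that add atoms: none
Why: Activated MnO2 oxidises the doubly activated (benzylic and propargylic) alcohol under neutral conditions, so the acid-sensitive tertiary allyl ether and the electron-rich carbinol are not ionised.

Step 8
Reactants: 9 1-{2,4-bis(methoxymethoxy)-3-methyl-6-[(2-methylbut-3-en-2-yl)oxy]phenyl}prop-2-yn-1-one
Product: 12 5,7-bis(methoxymethoxy)-6-methyl-8-(3-methylbut-2-en-1-yl)-4H-chromen-4-one, via dienone 10 (not isolated), via hydroxy ynone 11 (not isolated)
Conditions: PhMe (0.02 M, degassed, base-washed glass), 115 °C; then Et3N (0.2 equiv), rt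
Reagents that add atoms: none
Why: On heating, the aryl 1,1-dimethylallyl ether of 9 undergoes the aromatic Claisen [3,3] shift through a chair transition state, which moves the C5 unit from O1 to C8 with allylic inversion (so it arrives as the 3-methylbut-2-enyl group) and gives dienone 10, whose enolisation to phenol 11 is irreversible; the O1–H just set free then adds to the β-carbon of the ethynyl ketone and closes ring C. The closest known reaction types are the Claisen rearrangement of aryl 1,1-dimethylallyl ethers to ortho-prenylphenols and the amine-promoted cyclisation of ortho-hydroxyaryl ethynyl ketones to chromones, here run in one flask. The pyranone closes by 6-endo-dig oxa-Michael addition; the 5-exo-dig alternative would need attack at the α-carbon against the polarisation of the ynone. No stereocentre is left in 12, since the sp3 centre of 10 is lost on aromatisation. The step needs C8 selectivity in the shift and O1 selectivity in the closure: shifts to C4a (acyl-bearing) or onward by Cope to C6 (methyl-bearing) give dienones that cannot aromatise and revert, and O5 and O7 stay blocked as acetals, so the only phenol that ever appears is O1, next to the new prenyl group and distal to the methyl group. The tertiary ether and the two extra alkoxy donors should allow the shift near 115 °C, below the temperature at which the MOM ethers or the ynone would suffer.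

Step 9
Reactants: 12 5,7-bis(methoxymethoxy)-6-methyl-8-(3-methylbut-2-en-1-yl)-4H-chromen-4-one; 13 4-(methoxymethoxy)phenylboronic acid
Product: 14 (2S)-5,7-bis(methoxymethoxy)-2-[4-(methoxymethoxy)phenyl]-6-methyl-8-(3-methylbut-2-en-1-yl)-2,3-dihydro-4H-chromen-4-one
Conditions: [Rh(OH)(cod)]2 (2.5 mol%), (S)-MeO-F12-BIPHEP (5.5 mol%), 13 (2.5 equiv), PhMe/H2O (10:1), 30 °C, no added base
Reagents that add atoms: none
Why: Rh(I)-catalysed asymmetric 1,4-addition of an arylboronic acid to a chromone (Hayashi–Miyaura type), in which the aryl–Rh species inserts C2=C3 from the Re face of C2 under control of the C2-symmetric bisphosphine and the oxa-π-allyl rhodium is protonated by water; the electron-poor ligand keeps the 5,7-dioxygenated chromone reactive near ambient temperature, the base-free medium avoids retro-oxa-Michael opening of the (2S)-flavanone, and the trisubstituted prenyl alkene does not compete as an acceptor.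

Step 10
Reactants: 14 (2S)-5,7-bis(methoxymethoxy)-2-[4-(methoxymethoxy)phenyl]-6-methyl-8-(3-methylbut-2-en-1-yl)-2,3-dihydro-4H-chromen-4-one
Product: 15 6-methyl-8-prenylnaringenin, (2S)-5,7-dihydroxy-2-(4-hydroxyphenyl)-6-methyl-8-(3-methylbut-2-en-1-yl)-2,3-dihydro-4H-chromen-4-one
Conditions: 3 M aq HCl/MeOH (1:5), 45 °C
Reagents that add atoms: none
Why: Acid-catalysed solvolysis of the three aryl methoxymethyl acetals to dimethoxymethane is a standard release of MOM-protected prenylflavanones; the trisubstituted alkene needs stronger acid to cyclise onto O7, and C2 is not labilised by acid because flavanone racemisation runs through base-mediated ring opening.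

**Compound list**

1 | 2-methylresorcinol (2-methylbenzene-1,3-diol) | Cc1c(O)cccc1O | starting material
2 | 1,3-bis(methoxymethoxy)-2-methylbenzene | COCOc1cccc(OCOC)c1C | intermediate
3 | 2-[3,5-bis(methoxymethoxy)-4-methylphenyl]-4,4,5,5-tetramethyl-1,3,2-dioxaborolane | COCOc1cc(B2OC(C)(C)C(C)(C)O2)cc(OCOC)c1C | intermediate (not isolated)
4 | 3,5-bis(methoxymethoxy)-4-methylphenol | COCOc1cc(O)cc(OCOC)c1C | intermediate
5 | 6-hydroxy-2,4-bis(methoxymethoxy)-3-methylbenzaldehyde | O=Cc1c(O)cc(OCOC)c(C)c1OCOC | intermediate
6 | 2,4-bis(methoxymethoxy)-3-methyl-6-[(2-methylbut-3-yn-2-yl)oxy]benzaldehyde | O=Cc1c(OC(C)(C)C#C)cc(OCOC)c(C)c1OCOC | intermediate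
7 | 2,4-bis(methoxymethoxy)-3-methyl-6-[(2-methylbut-3-en-2-yl)oxy]benzaldehyde | O=Cc1c(OC(C)(C)C=C)cc(OCOC)c(C)c1OCOC | intermediate
8 | 1-{2,4-bis(methoxymethoxy)-3-methyl-6-[(2-methylbut-3-en-2-yl)oxy]phenyl}prop-2-yn-1-ol (racemic) | C#CC(O)c1c(OC(C)(C)C=C)cc(OCOC)c(C)c1OCOC | intermediate
9 | 1-{2,4-bis(methoxymethoxy)-3-methyl-6-[(2-methylbut-3-en-2-yl)oxy]phenyl}prop-2-yn-1-one | C#CC(=O)c1c(OC(C)(C)C=C)cc(OCOC)c(C)c1OCOC | intermediate
10 | 3,5-bis(methoxymethoxy)-4-methyl-6-(3-methylbut-2-en-1-yl)-2-(prop-2-ynoyl)cyclohexa-2,4-dien-1-one (racemic) | C#CC(=O)C1=C(OCOC)C(C)=C(OCOC)C(CC=C(C)C)C1=O | intermediate (not isolated)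
11 | 1-[2-hydroxy-4,6-bis(methoxymethoxy)-5-methyl-3-(3-methylbut-2-en-1-yl)phenyl]prop-2-yn-1-one | C#CC(=O)c1c(O)c(CC=C(C)C)c(OCOC)c(C)c1OCOC | intermediate (not isolated)
12 | 5,7-bis(methoxymethoxy)-6-methyl-8-(3-methylbut-2-en-1-yl)-4H-chromen-4-one | CC(C)=CCc1c(OCOC)c(C)c(OCOC)c2c1OC=CC2=O | intermediate
13 | 4-(methoxymethoxy)phenylboronic acid | COCOc1ccc(B(O)O)cc1 | starting material
14 | (2S)-5,7-bis(methoxymethoxy)-2-[4-(methoxymethoxy)phenyl]-6-methyl-8-(3-methylbut-2-en-1-yl)-2,3-dihydro-4H-chromen-4-one | CC(C)=CCc1c(OCOC)c(C)c(OCOC)c2c1O[C@H](c1ccc(OCOC)cc1)CC2=O | intermediate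
15 | 6-methyl-8-prenylnaringenin, (2S)-5,7-dihydroxy-2-(4-hydroxyphenyl)-6-methyl-8-(3-methylbut-2-en-1-yl)-2,3-dihydro-4H-chromen-4-one | CC(C)=CCc1c(O)c(C)c(O)c2c1O[C@H](c1ccc(O)cc1)CC2=O | target

**Step count and risks**

Total step count: 10. Longest linear sequence: 10 steps (from 1; 13 is bought and enters in step 9).

The three steps most likely to fail:

Step 8. The risk is thermal loss before the sigmatropic shift: the terminal ynone may oligomerise, or the tertiary allyl ether may ionise and shed its C5 unit as isoprene. The fallback sets out from 7 and comes back at 12; it separates the rearrangement from the ring closure and runs it on the thermally robust aldehyde. Heating 7 in toluene at 110 °C should give 2-hydroxy-4,6-bis(methoxymethoxy)-5-methyl-3-(3-methylbut-2-en-1-yl)benzaldehyde F1. Ethynylmagnesium bromide (2.5 equiv, THF, 0 °C) should add to it to give the racemic diol 2-(1-hydroxyprop-2-yn-1-yl)-3,5-bis(methoxymethoxy)-4-methyl-6-(3-methylbut-2-en-1-yl)phenol F2. MnO2 in CH2Cl2 should oxidise this to hydroxy ynone 11, which should close to 12 on addition of Et3N.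

Step 9. The risk is slow carbometalation of the electron-rich 5,7-dioxygenated chromone, so that protodeboronation of 13 outruns the addition, or erosion of enantiopurity through reversible opening of the product. The fallback sets out from 12 and comes back at 14; it sets the stereocentre by kinetic resolution instead of in the C–C bond formation. Addition of 13 to 12 with the more active phosphine-free diene catalyst [Rh(OH)(cod)]2 (dioxane/H2O, 50 °C) should give racemic 5,7-bis(methoxymethoxy)-2-[4-(methoxymethoxy)phenyl]-6-methyl-8-(3-methylbut-2-en-1-yl)chroman-4-one F3. Asymmetric transfer hydrogenation (Cp*RhCl(TsDPEN), HCO2H/Et3N, EtOAc, rt, catalyst antipode chosen so that the (2R)-ketone is reduced faster) run to about half conversion should turn the (2R)-ketone into the cis-alcohol (2R,4R)-5,7-bis(methoxymethoxy)-2-[4-(methoxymethoxy)phenyl]-6-methyl-8-(3-methylbut-2-en-1-yl)chroman-4-ol F4. The (2S)-ketone 14 should remain and is separated by chromatography.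

Step 10. The risk is Brønsted-acid activation of the C8 prenyl alkene (closure onto O7 to a dimethylchroman ring, or addition of HCl or methanol) competing with the slow cleavage of the hydrogen-bonded 5-O acetal. The fallback sets out from 14 and comes back at 15; it exchanges the acetals for silyl ethers without protic acid and then desilylates under neutral conditions. TESOTf/2,2′-bipyridyl (CH2Cl2, 0 °C) should convert the three aryl MOM ethers into triethylsilyl ethers and give (2S)-6-methyl-8-(3-methylbut-2-en-1-yl)-5,7-bis(triethylsilyloxy)-2-[4-(triethylsilyloxy)phenyl]chroman-4-one F5. KHF2 in MeOH at rt should then release 15.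

**Further compounds**

F1 | step 8 | 2-hydroxy-4,6-bis(methoxymethoxy)-5-methyl-3-(3-methylbut-2-en-1-yl)benzaldehyde | O=Cc1c(O)c(CC=C(C)C)c(OCOC)c(C)c1OCOC
F2 | step 8 | 2-(1-hydroxyprop-2-yn-1-yl)-3,5-bis(methoxymethoxy)-4-methyl-6-(3-methylbut-2-en-1-yl)phenol (racemic) | C#CC(O)c1c(O)c(CC=C(C)C)c(OCOC)c(C)c1OCOC
F3 | step 9 | racemic 5,7-bis(methoxymethoxy)-2-[4-(methoxymethoxy)phenyl]-6-methyl-8-(3-methylbut-2-en-1-yl)chroman-4-one | CC(C)=CCc1c(OCOC)c(C)c(OCOC)c2c1OC(c1ccc(OCOC)cc1)CC2=O
F4 | step 9 | (2R,4R)-5,7-bis(methoxymethoxy)-2-[4-(methoxymethoxy)phenyl]-6-methyl-8-(3-methylbut-2-en-1-yl)chroman-4-ol | CC(C)=CCc1c(OCOC)c(C)c(OCOC)c2c1O[C@@H](c1ccc(OCOC)cc1)C[C@H]2O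
F5 | step 10 | (2S)-6-methyl-8-(3-methylbut-2-en-1-yl)-5,7-bis(triethylsilyloxy)-2-[4-(triethylsilyloxy)phenyl]chroman-4-one | CC(C)=CCc1c(O[Si](CC)(CC)CC)c(C)c(O[Si](CC)(CC)CC)c2c1O[C@H](c1ccc(O[Si](CC)(CC)CC)cc1)CC2=O
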